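**Vessel and charge.** A closed, stirred, isothermal vessel holds a racemic substrate, reagent, single-handed free catalyst and a trace of precatalyst. Two earlier runs differ in precatalyst, and the new flask carries more of it.

| setting | blue | violet | flask |
|---|---|---|---|
| left-handed substrate | 0.050 M | 0.050 M | 0.050 M |
| right-handed substrate | 0.050 M | 0.050 M | 0.050 M |
| reagent | 0.20 M | 0.20 M | 0.200 M |
| free catalyst | 2.5 mM | 2.5 mM | 2.5 mM |
| precatalyst | 38 µM | 56 µM | 75 µM |
| remark | run made earlier | run made earlier |  |
| time |  |  | 3.0 min |

- blue (time / min: left-handed product / %, right-handed product / %): 0.250: 9.1, 1.3; 0.500: 13.4, 1.9; 1.33: 21.0, 3.7; 3.00: 26.4, 4.1
- violet (time / min: left-handed product / %, right-handed product / %): 0.417: 12.1, 2.2; 1.00: 18.9, 3.0; 2.00: 23.2, 3.8; 3.00: 26.3, 4.4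

(scatter of a reading: 0.3 percentage points)

* left-handed product and right-handed product together, in percent of the left-handed substrate and right-handed substrate charged together, at 3.0 min
* excess of left-handed product over right-handed product in the product at 3.0 min
* whether the exchange between left-handed substrate and right-handed substrate keeps pace with the reaction: how far the product's excess at 3.0 min gets from its value without exchange to its value with instant exchange (above 80 % keeps pace, below 20 % hardly takes part, else lags behind)

- free catalyst is single-handed; left-handed substrate and right-handed substrate are mirror images of each other, charged as a racemate, each of them at the stated concentration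
- an excess is the difference of the two amounts in percent of their sum
- an excess is below zero if the other one leads

**Fastest rung.** Blue gains 9.1 % of left-handed product in its first 0.250 min, but 5.4 percentage points over its last 1.67 min. That pace falls much further than the left-handed substrate does, since 47.2 % of its charge still stands by the product count. So the working catalyst appears to fade, and blue slows with substrate present.

**Middle rung.** While the catalyst works, the two substrates compete. The selectivity factor s is the logarithm of the unreacted fraction of left-handed substrate divided by the logarithm of that of right-handed substrate, each fraction being one minus twice the product's percent. The blue and violet readings at 3.00 min average s = 8.44. This reading presumes no exchange.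

**Slowest rung.** Instant exchange holds the substrates equal, so the excess would be (s − 1)/(s + 1) = 78.8 %. The runs read 72.2 % on average, which is lower. Precatalyst rises from 38 µM to 56 µM between blue and violet, yet the totals differ by 0.2 points, within the scatter. Taking precatalyst as the likely feed of exchange, a guess, this reckoning expects the new flask to stay near 30.6 % and 72.2 %, with exchange hardly taking part, though s itself rests on that presumption.

**Forecast and result.** The forecast gives 30.7 %, an excess of 72.5 % and "hardly takes part", noting that “no dose response shows”. The flask gives 30.4 % and 71.4 %, and exchange hardly takes part, getting 2.4 % of the way. Its own products give s = 8.11.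

    reagent + free catalyst + left-handed substrate → free catalyst + left-handed product (k = 37.0 L² mol⁻² s⁻¹)
    left-handed substrate + racemization catalyst ⇌ right-handed substrate + racemization catalyst, rate k2*[racemization catalyst]*[left-handed substrate] forward; the back reaction follows from the equilibrium constant (k = 15.0 L mol⁻¹ s⁻¹)
    2 free catalyst → spent catalyst (k = 11.0 L mol⁻¹ s⁻¹)
    reagent + free catalyst + right-handed substrate → free catalyst + right-handed product (k = 4.60 L² mol⁻² s⁻¹)
    precatalyst → racemization catalyst (k = 0.00310 s⁻¹)

**Early stop.** The largest single effect on this flask is free catalyst pairing into spent catalyst, which holds conversion at 30.4 % against 60.9 % without that step. The same early stop keeps the excess at 71.4 % rather than 54.5 %. The neighbour with 0.50 M of reagent travels further along the same curve. Its left-handed product reaches 42.7 %, from which s gives 10.2 % of right-handed product against the 10.3 % it holds, and its excess stands at 61.0 %.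

(The numbers in the tables were computed from invented constants; noise was put on by code.)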